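The route rests on removing O1 from lactone ring B. O1 bridges the C2 carbonyl and C8a of ring A, so its excision leaves a 3-arylindan-1-one whose C1–C7a bond marks the insertion site. An acid-catalysed Baeyer–Villiger oxidation puts the oxygen on a carbon that lies meta to the C7 oxygen and beside crowded C4a. In the same operation it enlarges the five-membered ketone to ring B without touching C4. The precursor is (R)-6-benzyloxy-3-(4-benzyloxy-3-methoxyphenyl)-4-chloroindan-1-one, made by an enantioselective reductive Heck cyclisation. Benzyl ethers tolerate acid and peracid, and chlorine holds C5 for a late Heck styrylation.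

Key step: step 6

Assumption: the (S)-bisphosphine in step 5 is taken to give the (R)-indanone. The sense of induction is to be verified on the first batch, and the equally available (R)-ligand is used if it proves opposite.

Numbering: primed locants refer to the acetophenone ring. Compounds 7 and 8 use indan-1-one numbering, and 9, 11 and 12 use chroman-2-one numbering.

Step 1
Reactants: 1 2',5'-dihydroxyacetophenone
Product: 2 1-[5-(benzyloxy)-2-hydroxyphenyl]ethan-1-one
Conditions: BnBr (1.05 equiv), K2CO3, acetone, reflux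
Reagents that add atoms: benzyl bromide, BrCc1ccccc1
Why: Williamson ether synthesis; the 2'-OH is tied up in a hydrogen bond to the ketone and is much less nucleophilic, so one equivalent of benzyl bromide should alkylate only the 5'-OH.

Step 2
Reactants: 2 1-[5-(benzyloxy)-2-hydroxyphenyl]ethan-1-one
Product: 3 1-[5-(benzyloxy)-3-chloro-2-hydroxyphenyl]ethan-1-one
Conditions: NCS (1.05 equiv), DMF, rt to 40 °C
Reagents that add atoms: N-chlorosuccinimide, O=C1CCC(=O)N1Cl
Why: Electrophilic aromatic chlorination; C3' is the only open site that is ortho to the free phenol and meta to the acetyl group, whereas C4' and C6' are para and ortho to the deactivating carbonyl, so chlorine should enter at C3'.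

Step 3
Reactants: 3 1-[5-(benzyloxy)-3-chloro-2-hydroxyphenyl]ethan-1-one; 4 4-(benzyloxy)-3-methoxybenzaldehyde (O-benzylvanillin)
Product: 5 (E)-1-[5-(benzyloxy)-3-chloro-2-hydroxyphenyl]-3-[4-(benzyloxy)-3-methoxyphenyl]prop-2-en-1-one
Conditions: KOH (50 % aq), EtOH, rt; then 1 M HCl, 0 °C
Reagents that add atoms: none
Why: Claisen–Schmidt condensation; the methyl ketone enolate adds to the non-enolisable aldehyde and E1cB loss of water gives the conjugated E-enone, while the benzyl ethers and the aryl chloride are inert to hydroxide and the phenoxide form disfavours closure to the flavanone.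

Step 4
Reactants: 5 (E)-1-[5-(benzyloxy)-3-chloro-2-hydroxyphenyl]-3-[4-(benzyloxy)-3-methoxyphenyl]prop-2-en-1-one
Product: 6 4-(benzyloxy)-2-{(E)-3-[4-(benzyloxy)-3-methoxyphenyl]prop-2-enoyl}-6-chlorophenyl trifluoromethanesulfonate
Conditions: Tf2O (1.2 equiv), pyridine, CH2Cl2, 0 °C
Reagents that add atoms: trifluoromethanesulfonic anhydride, O=S(=O)(OS(=O)(=O)C(F)(F)F)C(F)(F)F
Why: O-sulfonylation of a phenol; the only free hydroxyl group is the 2'-OH, and the cold, weakly basic medium should leave the enone geometry intact and suppress oxa-Michael closure.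

Step 5
Reactants: 6 4-(benzyloxy)-2-{(E)-3-[4-(benzyloxy)-3-methoxyphenyl]prop-2-enoyl}-6-chlorophenyl trifluoromethanesulfonate
Product: 7 (R)-6-(benzyloxy)-3-[4-(benzyloxy)-3-methoxyphenyl]-4-chloro-2,3-dihydro-1H-inden-1-one
Conditions: Pd(OAc)2 (10 mol %), (S)-3,5-Xyl-MeOBIPHEP (12 mol %), proton sponge (2.5 equiv), DMF, 90 °C
Reagents that add atoms: none
Why: Enantioselective intramolecular reductive Heck reaction, known for 2'-sulfonyloxychalcones; zerovalent palladium inserts into the C–OTf bond rather than the inert C–Cl bond, the cationic aryl-palladium species bearing the chiral bisphosphine adds to one face of the enone to form C3–C3a and set C3 as R, and hydride from an N-methyl group of the amine releases the saturated ketone.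

Step 6
Reactants: 7 (R)-6-(benzyloxy)-3-[4-(benzyloxy)-3-methoxyphenyl]-4-chloro-2,3-dihydro-1H-inden-1-one
Product: 9 (R)-7-(benzyloxy)-4-[4-(benzyloxy)-3-methoxyphenyl]-5-chlorochroman-2-one, via Criegee adduct 8 (not isolated)
Conditions: mCPBA (3 equiv), TsOH·H2O (20 mol %), CH2Cl2, 0 °C to rt, dark; aq Na2SO3, then cold aq NaHCO3 wash
Reagents that add atoms: mCPBA (3-chloroperoxybenzoic acid), O=C(OO)c1cccc(Cl)c1
Why: Baeyer–Villiger oxidation, known for 3-aryl-1-indanones: the protonated C1 carbonyl of 7 takes up the peracid to give Criegee adduct 8, and the C1–C7a bond, aligned antiperiplanar to the O–O bond, shifts to oxygen as 3-chlorobenzoate departs. Ring B is thus closed not by a cyclisation but by a 1,2-shift ring expansion from five to six members that forms O1–C8a and O1–C2 together. No stereocentre is created; C4 (C3 of 7) takes no part in the shift, bears no acidic hydrogen and should keep its R configuration. The selectivity needed is migration of the sp2 carbon C7a over the primary C2 methylene, which rests on the better ability of an aryl carbon to carry positive charge in the transition state, helped by the ortho alkyl branch at C3a and only moderately eroded by the meta chlorine and meta benzyloxy groups. Chemoselectivity comes from the substrate design, since 7 holds no alkene, free phenol or acetal, and its benzyl ethers and aryl chloride are inert to TsOH and peracid.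

Step 7
Reactants: 9 (R)-7-(benzyloxy)-4-[4-(benzyloxy)-3-methoxyphenyl]-5-chlorochroman-2-one; 10 1-(benzyloxy)-4-ethenyl-2-methoxybenzene (4-benzyloxy-3-methoxystyrene)
Product: 11 (R)-7-(benzyloxy)-4-[4-(benzyloxy)-3-methoxyphenyl]-5-{(E)-2-[4-(benzyloxy)-3-methoxyphenyl]ethenyl}chroman-2-one
Conditions: Pd2(dba)3 (2.5 mol %), P(t-Bu)3·HBF4 (10 mol %), Cy2NMe (1.5 equiv), dry 1,4-dioxane, 100–110 °C
Reagents that add atoms: none
Why: Mizoroki–Heck reaction of an aryl chloride enabled by the bulky electron-rich phosphine; syn carbopalladation at the unsubstituted styrene terminus and syn β-hydride elimination should give the E-stilbene, the C5–Cl carbon is meta to both ring A oxygens and so not deactivated, and the hindered tertiary amine in dry solvent leaves the aryl lactone and C4 untouched.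

Step 8
Reactants: 11 (R)-7-(benzyloxy)-4-[4-(benzyloxy)-3-methoxyphenyl]-5-{(E)-2-[4-(benzyloxy)-3-methoxyphenyl]ethenyl}chroman-2-one
Product: 12 (R)-7-hydroxy-4-(4-hydroxy-3-methoxyphenyl)-5-[(E)-2-(4-hydroxy-3-methoxyphenyl)ethenyl]chroman-2-one (CNP0277187.1)
Conditions: AlCl3 (9 equiv), PhNMe2 (12 equiv), CH2Cl2, 0 °C; then cold 1 M HCl
Reagents that add atoms: none
Why: Lewis acid-assisted dealkylation of aryl benzyl ethers, a combination established on benzyl-protected hydroxystilbenes; AlCl3 activates each ether oxygen and the aniline removes the benzyl group by SN2 attack while scavenging HCl, so no free Brønsted acid meets the stilbene, and the methyl ethers, the lactone and C4 should react far more slowly at 0 °C.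

Compound list
1 | 2',5'-dihydroxyacetophenone | CC(=O)c1cc(O)ccc1O | starting material
2 | 1-[5-(benzyloxy)-2-hydroxyphenyl]ethan-1-one | CC(=O)c1cc(OCc2ccccc2)ccc1O | intermediate
3 | 1-[5-(benzyloxy)-3-chloro-2-hydroxyphenyl]ethan-1-one | CC(=O)c1cc(OCc2ccccc2)cc(Cl)c1O | intermediate
4 | 4-(benzyloxy)-3-methoxybenzaldehyde | COc1cc(C=O)ccc1OCc1ccccc1 | starting material
5 | (E)-1-[5-(benzyloxy)-3-chloro-2-hydroxyphenyl]-3-[4-(benzyloxy)-3-methoxyphenyl]prop-2-en-1-one | COc1cc(/C=C/C(=O)c2cc(OCc3ccccc3)cc(Cl)c2O)ccc1OCc1ccccc1 | intermediate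
6 | 4-(benzyloxy)-2-{(E)-3-[4-(benzyloxy)-3-methoxyphenyl]prop-2-enoyl}-6-chlorophenyl trifluoromethanesulfonate | COc1cc(/C=C/C(=O)c2cc(OCc3ccccc3)cc(Cl)c2OS(=O)(=O)C(F)(F)F)ccc1OCc1ccccc1 | intermediate
7 | (R)-6-(benzyloxy)-3-[4-(benzyloxy)-3-methoxyphenyl]-4-chloro-2,3-dihydro-1H-inden-1-one | O(Cc1ccccc1)c1cc(Cl)c2c(c1)C(=O)C[C@@H]2c1ccc(OCc2ccccc2)c(OC)c1 | intermediate
8 | (3R)-6-(benzyloxy)-3-[4-(benzyloxy)-3-methoxyphenyl]-4-chloro-1-hydroxy-2,3-dihydro-1H-inden-1-yl 3-chlorobenzenecarboperoxoate (Criegee adduct, both C1 epimers) | O(Cc1ccccc1)c1cc(Cl)c2c(c1)C(O)(OOC(=O)c1cccc(Cl)c1)C[C@@H]2c1ccc(OCc2ccccc2)c(OC)c1 | intermediate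
9 | (R)-7-(benzyloxy)-4-[4-(benzyloxy)-3-methoxyphenyl]-5-chlorochroman-2-one | O(Cc1ccccc1)c1cc(Cl)c2c(c1)OC(=O)C[C@@H]2c1ccc(OCc2ccccc2)c(OC)c1 | intermediate
10 | 1-(benzyloxy)-4-ethenyl-2-methoxybenzene | COc1cc(C=C)ccc1OCc1ccccc1 | starting material
11 | (R)-7-(benzyloxy)-4-[4-(benzyloxy)-3-methoxyphenyl]-5-{(E)-2-[4-(benzyloxy)-3-methoxyphenyl]ethenyl}chroman-2-one | COc1cc(/C=C/c2cc(OCc4ccccc4)cc3c2[C@@H](c2ccc(OCc4ccccc4)c(OC)c2)CC(=O)O3)ccc1OCc1ccccc1 | intermediate
12 | (R)-7-hydroxy-4-(4-hydroxy-3-methoxyphenyl)-5-[(E)-2-(4-hydroxy-3-methoxyphenyl)ethenyl]chroman-2-one | COc1cc(/C=C/c2cc(O)cc3c2[C@@H](c2ccc(O)c(OC)c2)CC(=O)O3)ccc1O | target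

Total step count: 8. Longest linear sequence: 8 steps (1 to 12); compounds 4 and 10 are purchased.

Steps most likely to fail

Step 6. The meta chlorine and meta benzyloxy group lower the migratory aptitude of C7a. The C2 methylene may therefore compete in the shift, or the oxidation may stall long enough for the peracid to attack the electron-rich pendant ring. The fallback sets out from 7 and returns at 9.
- Bromination of 7 with PhNMe3Br3 in THF at 0 °C goes through the enol and should enter anti to the C3 aryl group. This should give (2S,3R)-6-(benzyloxy)-3-[4-(benzyloxy)-3-methoxyphenyl]-2-bromo-4-chloroindan-1-one F1.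
- A halogen-bearing carbon is a very poor migrating group, as the oxidation of 2-halocyclohexanones to α-halolactones shows, and the carbonyl becomes more electrophilic. mCPBA and TsOH·H2O in CH2Cl2 should therefore deliver only the aryl-shifted (3S,4R)-7-(benzyloxy)-4-[4-(benzyloxy)-3-methoxyphenyl]-3-bromo-5-chlorochroman-2-one F2.
- F2 is kept away from base, which could eliminate HBr towards the achiral coumarin. It is reduced at once with Zn dust in AcOH/THF at room temperature to 9.

Step 5. The chlorine next to the palladium-bearing carbon may erode facial selectivity in the insertion. Premature hydride capture may remove the triflate without cyclisation, and S–O hydrolysis of the crowded triflate may return the phenol. The fallback sets out from 6 and returns at 7.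
- Miyaura borylation (PdCl2(dppf), B2pin2, KOAc, dioxane, 80 °C) should give (E)-1-[5-(benzyloxy)-3-chloro-2-(4,4,5,5-tetramethyl-1,3,2-dioxaborolan-2-yl)phenyl]-3-[4-(benzyloxy)-3-methoxyphenyl]prop-2-en-1-one F3.
- F3 is closed by the known rhodium-catalysed asymmetric intramolecular 1,4-addition of boryl chalcones ([Rh(C2H4)2Cl]2, the MonoPhos enantiomer that leads to R, aq K3PO4, toluene, rt to 60 °C) to 7. The stereocentre is then set by a different metal and ligand class.

Step 8. Chelation by the newly freed aluminium phenoxides may cause loss of an adjacent methyl ether. Lewis acid may also trigger attack of the pendant ring on the electron-rich stilbene. The fallback sets out from 9 and returns at 12, and it removes the benzyl groups before any alkene is present.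
- BCl3 and pentamethylbenzene in CH2Cl2 at −78 °C should give (R)-5-chloro-7-hydroxy-4-(4-hydroxy-3-methoxyphenyl)chroman-2-one F4.
- F4 is coupled without protecting groups with commercial 2-methoxy-4-vinylphenol (COc1cc(C=C)ccc1O). The conditions are Pd2(dba)3, P(t-Bu)3·HBF4, Cy2NMe and a trace of BHT in dioxane at 100 °C, giving 12 directly.

Further compounds
F1 | step 6 | (2S,3R)-6-(benzyloxy)-3-[4-(benzyloxy)-3-methoxyphenyl]-2-bromo-4-chloro-2,3-dihydro-1H-inden-1-one | O(Cc1ccccc1)c1cc(Cl)c2c(c1)C(=O)[C@@H](Br)[C@@H]2c1ccc(OCc2ccccc2)c(OC)c1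
F2 | step 6 | (3S,4R)-7-(benzyloxy)-4-[4-(benzyloxy)-3-methoxyphenyl]-3-bromo-5-chlorochroman-2-one | O(Cc1ccccc1)c1cc(Cl)c2c(c1)OC(=O)[C@@H](Br)[C@@H]2c1ccc(OCc2ccccc2)c(OC)c1
F3 | step 5 | (E)-1-[5-(benzyloxy)-3-chloro-2-(4,4,5,5-tetramethyl-1,3,2-dioxaborolan-2-yl)phenyl]-3-[4-(benzyloxy)-3-methoxyphenyl]prop-2-en-1-one | COc1cc(/C=C/C(=O)c2cc(OCc3ccccc3)cc(Cl)c2B4OC(C)(C)C(C)(C)O4)ccc1OCc1ccccc1
F4 | step 8 | (R)-5-chloro-7-hydroxy-4-(4-hydroxy-3-methoxyphenyl)chroman-2-one | Oc1cc(Cl)c2c(c1)OC(=O)C[C@@H]2c1ccc(O)c(OC)c1
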